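## Structural features

The target is a 1,7,8,8a-tetrahydro-6H-isochromen-6-one. A cyclohexenone (ring A: C4a, C5, C6, C7, C8, C8a) is fused through C4a–C8a to a pyran (ring B: C1, O2, C3, C4), so that O2–C3=C4–C4a=C5–C6=O is a doubly vinylogous ester with chlorine on C5. Ring A carries three contiguous stereocentres: the tertiary carbinol C7, the secondary carbinol C8 and the ring-fusion carbon C8a, with O7, O8 and C1 all on one face. C3 bears an E C1'=C2' alkene ending in the tertiary allylic carbinol C3', which is bonded to C2'' of a 2,3-trans-disubstituted oxolane (ring C). C3', C2'' and C3'' are therefore three contiguous stereocentres, the first fully substituted. The dienyl carbinol at C3' ionises in acid; the α-ketol/β-hydroxy enone array of ring A can cleave by retro-aldol or dehydrate toward a phenol in base; C8a–H is the γ-hydrogen of the enone and can be epimerised. The real difficulty is that the two stereochemical clusters are separated by a flat, achiral dienyl enol ether, so neither can control the other, and C3' has no hydrogen through which it could be corrected later. The key step uses the fact that the ring oxygen O1'' on C2'' and the hydroxyl on C3' sit on adjacent carbons. That is the pattern left by an oxo-metal adding across a Z C2''=C3' alkene tethered through C3''–C4''–C5'' to a hydroxyl.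

## Logic of the disconnections

**38 ⇒ 37.** The O2–C3 bond is cut. C3 is the δ-carbon of the C6 carbonyl through C4a=C5 and a C3≡C4 alkyne, so the enol ether is the retron of a conjugate addition of the C1 hydroxyl. Ring B disappears and the alkyne becomes available for a coupling. The forward step must close 6-endo and must leave C8a–H untouched.

**37 ⇒ 36 + 20.** The C4–C4a bond is cut. This is the one place where the molecule divides into its two stereochemical clusters, each of roughly equal size. The forward coupling must tolerate four free hydroxyls and needs a leaving group on C4a with chlorine already on C5.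

**36 ⇒ 35 ⇒ 34 ⇒ 33.** Functional groups only: the acetonide, the triflyl group and the chlorine are removed in turn. The acetal is taken off before fragment union so that no acid meets the C3' carbinol. The demand is O-sulfonylation at the C4a oxygen of an unsymmetrical 1,3-dione rather than at the C6 oxygen.

**33 ⇒ 32.** The C5–C6 bond is cut (Claisen retron of a 1,3-dione). The acyl donor is chosen to be the lactone whose alkoxy oxygen is the C1 oxygen, so the forward step closes ring A and frees the C1 hydroxyl together. The demand is enolisation at the C5 methyl only, because the C8a enolate would expel the lactone oxygen.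

**32 ⇒ 31 ⇒ 30 ⇒ 29.** The C7–O and C8–O bonds are cut (syn-dihydroxylation of a ring alkene). In the lactone the C8a substituent is the future C4a and the ring CH2 is the future C1. A diol trans to that substituent is therefore the all-cis O7/O8/C1 array of ring A. The C4a carbon is kept as a carbinol until after the osmylation, because a ketone there would make C8a–H doubly activated.

**29 ⇒ 28 ⇒ 26 + 27; 26 ⇒ 25 ⇒ 23 + 24; 23 ⇒ 21 + 22.** The C7=C8 bond is cut (ring-closing metathesis), then the ester, then the C8a–C4a bond (auxiliary-controlled aldol). The whole triad of ring A is traced to one auxiliary-set centre, C8a. The carbinol centre made beside it is later oxidised away.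

**20 ⇒ 17 + 18; 17 ⇒ 16 ⇒ 15 ⇒ 14.** The enyne is cut at its sp–sp2 bond, and the E C1'=C2' alkene at the aldehyde (iodo-olefination). The forward steps must not touch the unprotected C3' carbinol, which has no α-hydrogen and so cannot epimerise.

**14 ⇒ 11 (key).** O1''–C2'' and C3'–O are cut together. Ring C and two stereocentres reduce to one stereocentre (C3'') and one alkene geometry. The stereochemical course was rechecked atom by atom: syn addition to the Z alkene of 11, on the face left open when C3''–H eclipses the alkene, gives 2''S,3''S,3'R as required. The design of 11 is changed in one respect. The allylic oxygen is a plain benzyl ether, not a 4-methoxybenzyl ether. The anisyl group can be ionised or oxidised by a Lewis-acidic high-valent rhenium oxide, and its later oxidative removal next to a free tertiary carbinol invites acetal formation. A silyl ether or free hydroxyl was excluded because perrhenate esters transpose allylic oxygen and would scramble the Z geometry.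

**11 ⇒ 10 ⇒ 8 ⇒ 7 ⇒ 5 + 6.** The C=C bond is cut (Z-selective phosphonate olefination). The Z-trisubstituted geometry is the demand; the silyl and benzyl groups are ordered so that only the C5'' hydroxyl is free in 11.

**5 ⇒ 4 ⇒ 2 ⇒ 1.** The C3'' stereocentre is traced to the hydrogenation of an exocyclic alkene. The aldehyde 5 is α-chiral and must be made and used cold.

## Other disconnections considered

**Alternative 1:** The cut is C5–C6 of ring A in the deschloro dienone A1. Forward, the carboxylic acid A2 (C6 carboxyl on C7, exocyclic C4a=C5 methylene on a preformed ring B) is turned into its chloride under neutral conditions with an α-chloroenamine. The terminus C5 of the dienol ether O2–C3=C4–C4a=C5 attacks it, and loss of the C5 proton gives A1.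
- In its favour: the carbonyl position is fixed by construction, so there is no site-selectivity question at a 1,3-dione. On this point it is better than the chosen plan. The nucleophile is activated exactly where it is needed.
- Against it here: A1 lacks chlorine, so an electrophilic chlorination must later choose C5 over C4 and the side-chain alkene. The C3' carbinol must be silylated, and the acetonide must be removed by acid with the dienyl carbinol present, which the chosen plan avoids. A2 is a cross-conjugated, acid-sensitive methylenepyran.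
- Comparison: on structure, it says nothing about how the oxolane/C3' pair or the ring A triad arise, so it addresses a different part of the problem. On mechanism, acylation of a dienol ether and an enolate Claisen closure are of comparable reliability. On step economy it is about equal before the extra chlorination and two deprotections are counted.

**Alternative 2:** The cuts are C4a–C8a and C7–C8. Forward, the furan A4 (a 3-methoxy-2-methylfuran tethered through C4–C3–O2–C1 to a Z-alkenylboronate) undergoes an intramolecular Diels–Alder reaction to the oxygen-bridged boronate A3.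
- In its favour: two C–C bonds, rings A and B, and the relative configuration of C7, C8 and C8a are formed in one thermal step. The bridging oxygen becomes the C7 hydroxyl and the boron the C8 hydroxyl. In bond economy this is better than the six steps the chosen plan spends on the same triad. The relative configuration rests on a concerted suprafacial addition, which is the equal of the osmylation.
- Against it here: a furan with an unactivated dienophile reacts reversibly and needs heat, with the C3' carbinol on board. The absolute sense depends on the single tether stereocentre C3, which is remote, flexible and later destroyed. A3 has ring B saturated at C3–C4, so a late dehydrogenation is needed as well as bridge opening, enol ether hydrolysis, C–B oxidation and chlorination.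
- Comparison: the cycloaddition itself is more economical than anything in the chosen plan, but the adjustments after it should consume most of that gain. Absolute control is weaker than with an auxiliary.

**Alternative 3:** The cuts are C7–O (dearomatising hydroxylation) and O2–C1. Forward, a flavin-dependent monooxygenase hydroxylates C7 of the resorcinol aldehyde A6. The side-chain ketone enol then adds to the formyl carbon and dehydrates to give the azaphilone A5.
- In its favour: A6 is an easily assembled aromatic. The enzyme sets C7 absolutely without protecting groups, and ring B forms by itself. For the bicyclic core this is better than the chosen plan in step and atom economy.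
- Against it here: A5 is two reductions from the target. The C8 ketone and the C1=C8a alkene must be reduced with control of C8 and C8a while the C6 carbonyl, the C3=C4 enol ether and the side-chain alkene are spared, and no obviously selective reagent exists. Chlorine is still missing. Acceptance of a substrate with a polar oxolane carbinol, and the sense of hydroxylation, depend on which enzyme of the class is used.
- Comparison: on structure, A6 still needs the oxolane carbinol, so the chosen key step or an equivalent remains necessary. On mechanism, the enzyme gives better control at C7 but no handle on C8 or C8a, where the chosen plan is stronger.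

Key step: step 8

Assumption: the (R)-BINAP ruthenium catalyst of step 1 is taken to give the 3S lactone and D-(−)-tartrate the 2R,3R epoxide of one fallback, as the usual models predict; the other antipode would be used if not.

## Route

Step 1
Reactants: 1 α-methylene-γ-butyrolactone (3-methylideneoxolan-2-one)
Product: 2 (3S)-3-methyloxolan-2-one
Conditions: H2 (50 atm), Ru(OAc)2[(R)-BINAP] (0.5 mol%), CH2Cl2, 50 °C
Reagents that add atoms: none
Why: Asymmetric hydrogenation of an exocyclic α-methylene lactone with a BINAP ruthenium diacetate catalyst; the lactone carbonyl binds the metal and the ligand antipode decides the face, setting C3'' (S).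

Step 2
Reactants: 2 (3S)-3-methyloxolan-2-one
Product: 4 (2S)-4-[(tert-butyldimethylsilyl)oxy]-N-methoxy-N,2-dimethylbutanamide, via hydroxy amide 3 (not isolated)
Conditions: MeNH(OMe)·HCl, AlMe3, CH2Cl2, 0 °C to rt; then tBuMe2SiCl, imidazole, DMF, rt
Reagents that add atoms: N,O-dimethylhydroxylamine hydrochloride, CNOC.Cl; tert-butyldimethylsilyl chloride, CC(C)(C)[Si](C)(C)Cl
Why: Aluminium amide aminolysis of a lactone (Weinreb amide formation) followed by silylation of the crude γ-hydroxy amide, which would otherwise relactonise; the stereocentre is not involved.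

Step 3
Reactants: 4 (2S)-4-[(tert-butyldimethylsilyl)oxy]-N-methoxy-N,2-dimethylbutanamide
Product: 5 (2S)-4-[(tert-butyldimethylsilyl)oxy]-2-methylbutanal
Conditions: iBu2AlH, THF, −78 °C
Reagents that add atoms: none
Why: Hydride reduction of an N-methoxy-N-methylamide stops at the aldehyde through the chelated tetrahedral intermediate; low temperature and direct use protect the α-stereocentre.

Step 4
Reactants: 5 (2S)-4-[(tert-butyldimethylsilyl)oxy]-2-methylbutanal; 6 methyl 2-[bis(2,2,2-trifluoroethoxy)phosphoryl]propanoate
Product: 7 methyl (2Z,4S)-6-[(tert-butyldimethylsilyl)oxy]-2,4-dimethylhex-2-enoate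
Conditions: KN(SiMe3)2, 18-crown-6, THF, −78 °C
Reagents that add atoms: none
Why: Still–Gennari olefination; the electron-poor phosphonate with a dissociated potassium counter-ion eliminates faster than the adducts equilibrate, which gives the Z-trisubstituted enoate, and the cold non-equilibrating conditions spare the α-stereocentre.

Step 5
Reactants: 7 methyl (2Z,4S)-6-[(tert-butyldimethylsilyl)oxy]-2,4-dimethylhex-2-enoate
Product: 8 (2Z,4S)-6-[(tert-butyldimethylsilyl)oxy]-2,4-dimethylhex-2-en-1-ol
Conditions: iBu2AlH, CH2Cl2, −78 °C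
Reagents that add atoms: none
Why: 1,2-Reduction of an enoate to the allylic alcohol with retention of the Z geometry.

Step 6
Reactants: 8 (2Z,4S)-6-[(tert-butyldimethylsilyl)oxy]-2,4-dimethylhex-2-en-1-ol; 9 benzyl bromide
Product: 10 {[(3S,4Z)-6-(benzyloxy)-3,5-dimethylhex-4-en-1-yl]oxy}(tert-butyl)dimethylsilane
Conditions: NaH, Bu4NI (cat.), THF, 0 °C to rt
Reagents that add atoms: none
Why: Williamson etherification; the benzyl ether is chosen because it cannot form a perrhenate ester, is not ionised by a Lewis-acidic oxidant, and later leaves by hydrogenolysis.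

Step 7
Reactants: 10 {[(3S,4Z)-6-(benzyloxy)-3,5-dimethylhex-4-en-1-yl]oxy}(tert-butyl)dimethylsilane
Product: 11 (3S,4Z)-6-(benzyloxy)-3,5-dimethylhex-4-en-1-ol
Conditions: Bu4NF, THF, 0 °C to rt
Reagents that add atoms: none
Why: Fluoride desilylation frees the single hydroxyl (C5''–OH) that is to carry rhenium.

Step 8
Reactants: 11 (3S,4Z)-6-(benzyloxy)-3,5-dimethylhex-4-en-1-ol
Product: 14 (2R)-1-(benzyloxy)-2-[(2S,3S)-3-methyloxolan-2-yl]propan-2-ol, via perrhenate ester 12 (not isolated), via reduced rhenium ester 13 (not isolated)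
Conditions: Re2O7, 2,6-lutidine, 4 Å molecular sieves, CH2Cl2, rt; then aq. NaHCO3
Reagents that add atoms: dirhenium heptoxide, O=[Re](=O)(=O)O[Re](=O)(=O)=O
Why: Re2O7 converts the primary alcohol into perrhenate ester 12; the alkoxide oxygen on heptavalent rhenium and one oxo ligand then add suprafacially across C2''=C3', reducing the metal to the pentavalent state in 13, whose hydrolysis frees the C3' hydroxyl. The closest known reaction type is the perrhenate-mediated syn-oxidative cyclisation of bishomoallylic alcohols to 2-(1-hydroxyalkyl)oxolanes. Ring C closes 5-exo-trig (O1''–C2''), the only mode in which the O–Re=O unit spans the alkene. C2'' and C3' are set relative to each other by the syn addition together with the Z geometry, which can give only the 2''S,3'R pair or its mirror image, never the C3' epimer. The absolute sense comes from C3'': allylic 1,3-strain against the Z-CH2OBn group holds C3''–H in the alkene plane, so the C4''–C5''–O tether lies on one face and delivers rhenium there, leaving the C3'' methyl trans to C3' (2''S,3''S). The step needs chemoselectivity, secured by a single alkene and a single free hydroxyl, and retention of the Z geometry, secured by the benzyl ether (no allylic perrhenate, so no transposition) and by 2,6-lutidine, which buffers perrhenic acid.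

Step 9
Reactants: 14 (2R)-1-(benzyloxy)-2-[(2S,3S)-3-methyloxolan-2-yl]propan-2-ol
Product: 15 (2R)-2-[(2S,3S)-3-methyloxolan-2-yl]propane-1,2-diol
Conditions: H2 (1 atm), Pd/C, EtOAc, rt
Reagents that add atoms: none
Why: Hydrogenolysis of a benzyl ether; the molecule has no other reducible group at this stage.

Step 10
Reactants: 15 (2R)-2-[(2S,3S)-3-methyloxolan-2-yl]propane-1,2-diol
Product: 16 (2S)-2-hydroxy-2-[(2S,3S)-3-methyloxolan-2-yl]propanal
Conditions: SO3·pyridine, DMSO, iPr2NEt, CH2Cl2, 0 °C
Reagents that add atoms: none
Why: Parikh–Doering oxidation of the primary hydroxyl of a 1,2-diol; activated DMSO does not cleave glycols, and the aldehyde has no α-hydrogen, so C3' is safe.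

Step 11
Reactants: 16 (2S)-2-hydroxy-2-[(2S,3S)-3-methyloxolan-2-yl]propanal
Product: 17 (2R,3E)-4-iodo-2-[(2S,3S)-3-methyloxolan-2-yl]but-3-en-2-ol
Conditions: CrCl2 (8 equiv), CHI3, THF/1,4-dioxane, 0 °C to rt
Reagents that add atoms: iodoform, IC(I)I
Why: Takai olefination; the geminal dichromium species made from CHI3 and divalent chromium adds to the aldehyde and eliminates to the E vinyl iodide, and the α-quaternary centre reinforces E selectivity. The free tertiary hydroxyl is expected to consume only one equivalent of the reductant as its alkoxide.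

Step 12
Reactants: 17 (2R,3E)-4-iodo-2-[(2S,3S)-3-methyloxolan-2-yl]but-3-en-2-ol; 18 ethynyltrimethylsilane
Product: 20 (2R,3E)-2-[(2S,3S)-3-methyloxolan-2-yl]hex-3-en-5-yn-2-ol, via silylated enyne 19 (not isolated)
Conditions: Pd(PPh3)2Cl2 (3 mol%), CuI (6 mol%), Et3N, THF, rt; then K2CO3, MeOH, rt
Reagents that add atoms: none
Why: Sonogashira coupling of a vinyl iodide proceeds with retention of the E geometry; methanolysis of the C–Si bond in the same flask gives the terminal enyne.

Step 13
Reactants: 21 (4S)-4-benzyl-1,3-oxazolidin-2-one; 22 (2E)-but-2-enoyl chloride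
Product: 23 (4S)-4-benzyl-3-[(2E)-but-2-enoyl]-1,3-oxazolidin-2-one
Conditions: n-BuLi, THF, −78 °C
Reagents that add atoms: none
Why: N-Acylation of the lithiated oxazolidinone.

Step 14
Reactants: 23 (4S)-4-benzyl-3-[(2E)-but-2-enoyl]-1,3-oxazolidin-2-one; 24 acetaldehyde
Product: 25 (4S)-4-benzyl-3-[(2S,3R)-2-ethenyl-3-hydroxybutanoyl]-1,3-oxazolidin-2-one
Conditions: Bu2BOTf, Et3N, CH2Cl2, −78 to 0 °C; then 24, −78 °C
Reagents that add atoms: none
Why: Evans syn-aldol reaction of the boron dienolate formed by γ-deprotonation, which reacts at its α-carbon through a closed chair transition state. The benzyl group of the auxiliary shields one enolate face and so sets C8a (2S in 25); the carbinol centre formed beside it is oxidised away in step 20.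

Step 15
Reactants: 25 (4S)-4-benzyl-3-[(2S,3R)-2-ethenyl-3-hydroxybutanoyl]-1,3-oxazolidin-2-one
Product: 26 (2R,3R)-2-ethenylbutane-1,3-diol
Conditions: LiBH4, MeOH (1 equiv), THF, 0 °C
Reagents that add atoms: none
Why: Reductive cleavage of the imide gives the primary alcohol (the future C1) and releases the auxiliary; the descriptor at C8a changes only because the priorities change.

Step 16
Reactants: 26 (2R,3R)-2-ethenylbutane-1,3-diol; 27 2-methylprop-2-enoyl chloride
Product: 28 (2R,3R)-2-ethenyl-3-hydroxybutyl 2-methylprop-2-enoate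
Conditions: 2,4,6-collidine, CH2Cl2, −78 to −30 °C
Reagents that add atoms: none
Why: Acylation with an acid chloride; the primary hydroxyl reacts far faster than the secondary one at low temperature, and a hindered pyridine base avoids conjugate addition to the methacrylate.

Step 17
Reactants: 28 (2R,3R)-2-ethenyl-3-hydroxybutyl 2-methylprop-2-enoate
Product: 29 (5R)-5-[(1R)-1-hydroxyethyl]-3-methyl-5,6-dihydro-2H-pyran-2-one
Conditions: second-generation Grubbs catalyst RuCl2(=CHPh)(PCy3)(H2IMes) (5 mol%), CH2Cl2 (5 mM), 40 °C
Reagents that add atoms: none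
Why: Ring-closing olefin metathesis of the vinyl group with the methacrylate gives the α-methyl unsaturated δ-lactone with loss of ethene; the ring holds C7=C8 in the geometry a cis diol requires.

Step 18
Reactants: 29 (5R)-5-[(1R)-1-hydroxyethyl]-3-methyl-5,6-dihydro-2H-pyran-2-one
Product: 30 (3R,4R,5R)-3,4-dihydroxy-5-[(1R)-1-hydroxyethyl]-3-methyloxan-2-one
Conditions: OsO4 (2 mol%), N-methylmorpholine N-oxide, citric acid, tBuOH/H2O, rt
Reagents that add atoms: osmium tetroxide, O=[Os](=O)(=O)=O; N-methylmorpholine N-oxide, C[N+]1([O-])CCOCC1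
Why: Catalytic osmylation (Upjohn conditions, with citric acid to speed turnover on the electron-poor alkene); OsO4 adds suprafacially to the face of C7=C8 opposite the allylic C8a side chain, which sets C7 and C8. O7 and O8 are cis to each other and trans to that chain; since the chain carbon becomes ring carbon C4a and the lactone CH2 becomes the C1 substituent, this is the all-cis O7/O8/C1 array of ring A.

Step 19
Reactants: 30 (3R,4R,5R)-3,4-dihydroxy-5-[(1R)-1-hydroxyethyl]-3-methyloxan-2-one
Product: 31 (3aR,7R,7aR)-7-[(1R)-1-hydroxyethyl]-2,2,3a-trimethyltetrahydro-4H-[1,3]dioxolo[4,5-c]pyran-4-one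
Conditions: 2,2-dimethoxypropane, pyridinium p-toluenesulfonate, acetone, rt
Reagents that add atoms: 2,2-dimethoxypropane, COC(C)(C)OC
Why: Ketalisation under equilibrating acid catalysis; the cis vicinal diol gives the five-membered acetonide in preference to a six-membered ketal through the side-chain hydroxyl, which stays free for oxidation.

Step 20
Reactants: 31 (3aR,7R,7aR)-7-[(1R)-1-hydroxyethyl]-2,2,3a-trimethyltetrahydro-4H-[1,3]dioxolo[4,5-c]pyran-4-one
Product: 32 (3aR,7S,7aR)-7-acetyl-2,2,3a-trimethyltetrahydro-4H-[1,3]dioxolo[4,5-c]pyran-4-one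
Conditions: Dess–Martin periodinane, NaHCO3, CH2Cl2, 0 °C to rt
Reagents that add atoms: none
Why: Periodinane oxidation of the secondary alcohol to the methyl ketone under buffered, base-free conditions, as required for a β-acyloxy ketone; it also removes the hydroxyl before it can migrate onto the lactone carbonyl.

Step 21
Reactants: 32 (3aR,7S,7aR)-7-acetyl-2,2,3a-trimethyltetrahydro-4H-[1,3]dioxolo[4,5-c]pyran-4-one
Product: 33 (3aR,7S,7aR)-7-(hydroxymethyl)-2,2,3a-trimethyltetrahydro-1,3-benzodioxole-4,6-dione
Conditions: LiN(iPr)2 (2.2 equiv), THF, −78 to −20 °C; then aq. NH4Cl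
Reagents that add atoms: none
Why: Intramolecular Claisen condensation; kinetic, irreversible deprotonation of the methyl group gives the C5 enolate, which attacks the lactone carbonyl C6 across the ring through a boat (a 2-oxabicyclo[2.2.2]octane-type tetrahedral intermediate). Collapse expels the C1 alkoxide, so ring A closes and the C1 hydroxyl is freed in one event, and the acidic dione is held as its enolate. No stereocentre is formed, and C8a keeps its configuration because it is never deprotonated.

Step 22
Reactants: 33 (3aR,7S,7aR)-7-(hydroxymethyl)-2,2,3a-trimethyltetrahydro-1,3-benzodioxole-4,6-dione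
Product: 34 (3aR,7S,7aR)-5-chloro-6-hydroxy-7-(hydroxymethyl)-2,2,3a-trimethyl-7,7a-dihydro-1,3-benzodioxol-4(3aH)-one (enol form of the 5-chloro-4,6-dione)
Conditions: N-chlorosuccinimide (1.0 equiv), CH2Cl2, 0 °C
Reagents that add atoms: N-chlorosuccinimide, O=C1CCC(=O)N1Cl
Why: Electrophilic chlorination of the enolised 1,3-dione at C5, its only nucleophilic carbon; one equivalent avoids the 5,5-dichloride.

Step 23
Reactants: 34 (3aR,7S,7aR)-5-chloro-6-hydroxy-7-(hydroxymethyl)-2,2,3a-trimethyl-7,7a-dihydro-1,3-benzodioxol-4(3aH)-one
Product: 35 (3aR,7S,7aR)-5-chloro-7-(hydroxymethyl)-2,2,3a-trimethyl-4-oxo-3a,4,7,7a-tetrahydro-1,3-benzodioxol-6-yl trifluoromethanesulfonate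
Conditions: PhNTf2, iPr2NEt, DMAP (cat.), CH2Cl2, 0 °C to rt
Reagents that add atoms: N-phenylbis(trifluoromethanesulfonimide), O=S(=O)(N(c1ccccc1)S(=O)(=O)C(F)(F)F)C(F)(F)F
Why: O-Sulfonylation of the dione enolate; the oxygen on C4a is flanked by the tertiary C8a, whereas that on C6 is flanked by the fully substituted, oxygen-bearing C7, so steric access and the inductive pull of O7 should both send the triflyl group to O4a. The neutral primary hydroxyl is not expected to react with this mild triflyl donor.

Step 24
Reactants: 35 (3aR,7S,7aR)-5-chloro-7-(hydroxymethyl)-2,2,3a-trimethyl-4-oxo-3a,4,7,7a-tetrahydro-1,3-benzodioxol-6-yl trifluoromethanesulfonate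
Product: 36 (4R,5R,6S)-2-chloro-4,5-dihydroxy-6-(hydroxymethyl)-4-methyl-3-oxocyclohex-1-en-1-yl trifluoromethanesulfonate
Conditions: CF3CO2H/H2O (4:1), 0 °C
Reagents that add atoms: none
Why: Acid hydrolysis of the acetonide on the acid-stable vinylogous acyl triflate, placed here so that no acid is needed once the acid-labile dienyl carbinol is present.

Step 25
Reactants: 36 (4R,5R,6S)-2-chloro-4,5-dihydroxy-6-(hydroxymethyl)-4-methyl-3-oxocyclohex-1-en-1-yl trifluoromethanesulfonate; 20 (2R,3E)-2-[(2S,3S)-3-methyloxolan-2-yl]hex-3-en-5-yn-2-ol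
Product: 38 (7R,8R,8aS)-5-chloro-7,8-dihydroxy-3-[(1E,3R)-3-hydroxy-3-[(2S,3S)-3-methyloxolan-2-yl]but-1-en-1-yl]-7-methyl-1,7,8,8a-tetrahydro-6H-isochromen-6-one, via ynenone 37 (not isolated)
Conditions: Pd(PPh3)2Cl2 (5 mol%), CuI (10 mol%), iPr2NEt, THF (degassed), 0 °C to rt, then 40 °C
Reagents that add atoms: none
Why: Sonogashira coupling at the C4a–O bond of the vinylogous acyl triflate (not at C5–Cl) forms C4–C4a; the hindered tertiary amine cannot displace the triflate by addition–elimination. The C1 hydroxyl then adds to C3, the δ-position of ynenone 37, in a 6-endo-dig conjugate addition, and protonation at C4 gives the dienone; attack at C4 (5-exo) would not be a conjugate addition, and the other hydroxyls cannot reach C3 without forming a bridged ring.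

## Compound list

1 | α-methylene-γ-butyrolactone (3-methylideneoxolan-2-one) | C=C1CCOC1=O | starting material
2 | (3S)-3-methyloxolan-2-one | C[C@H]1CCOC1=O | intermediate
3 | (2S)-4-hydroxy-N-methoxy-N,2-dimethylbutanamide | C[C@@H](CCO)C(=O)N(C)OC | intermediate
4 | (2S)-4-[(tert-butyldimethylsilyl)oxy]-N-methoxy-N,2-dimethylbutanamide | C[C@@H](CCO[Si](C)(C)C(C)(C)C)C(=O)N(C)OC | intermediate
5 | (2S)-4-[(tert-butyldimethylsilyl)oxy]-2-methylbutanal | C[C@@H](CCO[Si](C)(C)C(C)(C)C)C=O | intermediate
6 | methyl 2-[bis(2,2,2-trifluoroethoxy)phosphoryl]propanoate | COC(=O)C(C)P(=O)(OCC(F)(F)F)OCC(F)(F)F | starting material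
7 | methyl (2Z,4S)-6-[(tert-butyldimethylsilyl)oxy]-2,4-dimethylhex-2-enoate | C[C@@H](CCO[Si](C)(C)C(C)(C)C)/C=C(/C)C(=O)OC | intermediate
8 | (2Z,4S)-6-[(tert-butyldimethylsilyl)oxy]-2,4-dimethylhex-2-en-1-ol | C[C@@H](CCO[Si](C)(C)C(C)(C)C)/C=C(/C)CO | intermediate
9 | benzyl bromide | BrCc1ccccc1 | starting material
10 | {[(3S,4Z)-6-(benzyloxy)-3,5-dimethylhex-4-en-1-yl]oxy}(tert-butyl)dimethylsilane | C[C@@H](CCO[Si](C)(C)C(C)(C)C)/C=C(/C)COCc1ccccc1 | intermediate
11 | (3S,4Z)-6-(benzyloxy)-3,5-dimethylhex-4-en-1-ol | C[C@@H](CCO)/C=C(/C)COCc1ccccc1 | intermediate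
12 | (3S,4Z)-6-(benzyloxy)-3,5-dimethylhex-4-en-1-yl perrhenate | C[C@@H](CCO[Re](=O)(=O)=O)/C=C(/C)COCc1ccccc1 | intermediate
13 | dioxorhenium alkoxide (pentavalent rhenium) of 14, bound through the C3' oxygen | C[C@H]1CCO[C@@H]1[C@](C)(O[Re](=O)=O)COCc1ccccc1 | intermediate
14 | (2R)-1-(benzyloxy)-2-[(2S,3S)-3-methyloxolan-2-yl]propan-2-ol | C[C@H]1CCO[C@@H]1[C@](C)(O)COCc1ccccc1 | intermediate
15 | (2R)-2-[(2S,3S)-3-methyloxolan-2-yl]propane-1,2-diol | C[C@H]1CCO[C@@H]1[C@](C)(O)CO | intermediate
16 | (2S)-2-hydroxy-2-[(2S,3S)-3-methyloxolan-2-yl]propanal | C[C@H]1CCO[C@@H]1[C@](C)(O)C=O | intermediate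
17 | (2R,3E)-4-iodo-2-[(2S,3S)-3-methyloxolan-2-yl]but-3-en-2-ol | C[C@H]1CCO[C@@H]1[C@](C)(O)/C=C/I | intermediate
18 | ethynyltrimethylsilane | C#C[Si](C)(C)C | starting material
19 | (2R,3E)-2-[(2S,3S)-3-methyloxolan-2-yl]-6-(trimethylsilyl)hex-3-en-5-yn-2-ol | C[C@H]1CCO[C@@H]1[C@](C)(O)/C=C/C#C[Si](C)(C)C | intermediate
20 | (2R,3E)-2-[(2S,3S)-3-methyloxolan-2-yl]hex-3-en-5-yn-2-ol | C[C@H]1CCO[C@@H]1[C@](C)(O)/C=C/C#C | intermediate
21 | (4S)-4-benzyl-1,3-oxazolidin-2-one | O=C1N[C@@H](Cc2ccccc2)CO1 | starting material
22 | (2E)-but-2-enoyl chloride | C/C=C/C(Cl)=O | starting material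
23 | (4S)-4-benzyl-3-[(2E)-but-2-enoyl]-1,3-oxazolidin-2-one | C/C=C/C(=O)N1C(=O)OC[C@@H]1Cc1ccccc1 | intermediate
24 | acetaldehyde | CC=O | starting material
25 | (4S)-4-benzyl-3-[(2S,3R)-2-ethenyl-3-hydroxybutanoyl]-1,3-oxazolidin-2-one | C=C[C@@H]([C@@H](C)O)C(=O)N1C(=O)OC[C@@H]1Cc1ccccc1 | intermediate
26 | (2R,3R)-2-ethenylbutane-1,3-diol | C=C[C@@H]([C@@H](C)O)CO | intermediate
27 | 2-methylprop-2-enoyl chloride | C=C(C)C(Cl)=O | starting material
28 | (2R,3R)-2-ethenyl-3-hydroxybutyl 2-methylprop-2-enoate | C=C[C@@H]([C@@H](C)O)COC(=O)C(C)=C | intermediate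
29 | (5R)-5-[(1R)-1-hydroxyethyl]-3-methyl-5,6-dihydro-2H-pyran-2-one | CC1=C[C@@H]([C@@H](C)O)COC1=O | intermediate
30 | (3R,4R,5R)-3,4-dihydroxy-5-[(1R)-1-hydroxyethyl]-3-methyloxan-2-one | C[C@@]1(O)[C@H](O)[C@@H]([C@@H](C)O)COC1=O | intermediate
31 | (3aR,7R,7aR)-7-[(1R)-1-hydroxyethyl]-2,2,3a-trimethyltetrahydro-4H-[1,3]dioxolo[4,5-c]pyran-4-one | C[C@@]1(OC(C)(C)O2)[C@H]2[C@@H]([C@@H](C)O)COC1=O | intermediate
32 | (3aR,7S,7aR)-7-acetyl-2,2,3a-trimethyltetrahydro-4H-[1,3]dioxolo[4,5-c]pyran-4-one | C[C@@]1(OC(C)(C)O2)[C@H]2[C@@H](C(C)=O)COC1=O | intermediate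
33 | (3aR,7S,7aR)-7-(hydroxymethyl)-2,2,3a-trimethyltetrahydro-1,3-benzodioxole-4,6-dione | O=C1CC(=O)[C@]2(C)OC(C)(C)O[C@@H]2[C@@H]1CO | intermediate
34 | (3aR,7S,7aR)-5-chloro-6-hydroxy-7-(hydroxymethyl)-2,2,3a-trimethyl-7,7a-dihydro-1,3-benzodioxol-4(3aH)-one | OC1=C(Cl)C(=O)[C@]2(C)OC(C)(C)O[C@@H]2[C@@H]1CO | intermediate
35 | (3aR,7S,7aR)-5-chloro-7-(hydroxymethyl)-2,2,3a-trimethyl-4-oxo-3a,4,7,7a-tetrahydro-1,3-benzodioxol-6-yl trifluoromethanesulfonate | O=S(=O)(OC1=C(Cl)C(=O)[C@]2(C)OC(C)(C)O[C@@H]2[C@@H]1CO)C(F)(F)F | intermediate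
36 | (4R,5R,6S)-2-chloro-4,5-dihydroxy-6-(hydroxymethyl)-4-methyl-3-oxocyclohex-1-en-1-yl trifluoromethanesulfonate | O=S(=O)(OC1=C(Cl)C(=O)[C@](C)(O)[C@H](O)[C@@H]1CO)C(F)(F)F | intermediate
37 | (4S,5R,6R)-2-chloro-5,6-dihydroxy-4-(hydroxymethyl)-3-[(3E,5R)-5-hydroxy-5-[(2S,3S)-3-methyloxolan-2-yl]hex-3-en-1-yn-1-yl]-6-methylcyclohex-2-en-1-one | C[C@H]1CCO[C@@H]1[C@](C)(O)/C=C/C#CC1=C(Cl)C(=O)[C@](C)(O)[C@H](O)[C@@H]1CO | intermediate
38 | (7R,8R,8aS)-5-chloro-7,8-dihydroxy-3-[(1E,3R)-3-hydroxy-3-[(2S,3S)-3-methyloxolan-2-yl]but-1-en-1-yl]-7-methyl-1,7,8,8a-tetrahydro-6H-isochromen-6-one | C[C@H]1CCO[C@@H]1[C@](C)(O)/C=C/C1=CC2=C(Cl)C(=O)[C@](C)(O)[C@H](O)[C@@H]2CO1 | target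

## Step count and least certain steps

Total: 25 steps. Longest linear sequence: 13 steps (steps 1–12, then 25; the core branch, steps 13–24 then 25, is equally long).

**Step 8 (key step).** The cyclisation may be slow, because the perrhenate ester is primary and the alkene is made less electron-rich by the allylic ether. Slow turnover would give perrhenic acid time to isomerise the alkene or attack the ether, which would erode the C3' configuration. The fallback sets out from 5 and returns at 15; it replaces syn addition to the Z alkene by anti addition to the E alkene. A Wittig reaction of 5 with Ph3P=C(CH3)CO2Et would give ethyl (2E,4S)-6-[(tert-butyldimethylsilyl)oxy]-2,4-dimethylhex-2-enoate F1, and iBu2AlH the E allylic alcohol F2. Sharpless epoxidation (Ti(OiPr)4, D-(−)-diisopropyl tartrate, tBuOOH) would set both epoxide carbons by reagent control in the epoxy alcohol F3. HF·pyridine would remove the silyl group to give the epoxy diol F4. A trace of camphorsulfonic acid would then close ring C by 5-exo attack of the C5'' hydroxyl at the secondary epoxide carbon with inversion, giving 15.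

**Step 21.** Proton transfer to the more substituted C8a enolate would expel the lactone oxygen by β-elimination. The acylation may also stall because the ring must adopt a boat. The fallback sets out from 31 and returns at 33; it closes ring A on an open chain. MeNH(OMe)·HCl/AlMe3 would open the lactone to the N-methoxy-N-methylamide diol F5, and tBuMe2SiCl would silylate the primary hydroxyl to give the silyl ether F6. Dess–Martin oxidation would give the keto amide F7, in which the β-oxygen is a poor leaving group. LiN(iPr)2 would then acylate the methyl ketone enolate with the amide to give the dione silyl ether F8, and HF·pyridine would return 33.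

**Step 23.** Sulfonylation may occur at the C6 oxygen, for instance if the neighbouring C1 hydroxyl hydrogen-bonds to the C4a oxygen and deactivates it. The fallback sets out from 34 and returns at 37; it uses that opposite site preference by replacing cross-coupling with carbonyl addition and transposition (Stork–Danheiser type). Methylation with Me3SiCHN2 in MeOH would give the C6 methyl enol ether F9. After deprotonation of its hydroxyl, the dilithium salt of 20 would add to the now free and less hindered C4a carbonyl to give the tertiary carbinol F10. Aqueous trifluoroacetic acid would hydrolyse the enol ether with loss of the C4a hydroxyl and remove the acetonide, giving 37, which closes to 38 as in step 25.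

**Step 25.** With three free hydroxyls and a base present, base-induced elimination toward a phenol or loss of the C8a configuration may compete with oxidative addition. Ring closure may also lag behind the coupling. The fallback sets out from 35 and 20 and returns at 38; it changes to a protected substrate and a π-acid closure. Sonogashira coupling on the acetonide would give the protected ynenone F11. Ph3PAuCl/AgOTf would close ring B without base to the acetonide of the target F12. Warm aqueous acetic acid would then remove the acetal.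

**Step 11.** Binding of divalent chromium by the free α-hydroxy aldehyde (as alkoxide or hemiacetal dimer) may stop the olefination short or lower the E selectivity. The fallback sets out from 16 and returns at 17. The Ohira–Bestmann reagent with K2CO3 in MeOH would give the alkyne (2R)-2-[(2S,3S)-3-methyloxolan-2-yl]but-3-yn-2-ol F13. Hydrozirconation with Cp2Zr(H)Cl followed by I2 would give the E vinyl iodide 17 by syn addition and retentive iodinolysis.

## Further compounds

F1 | step 8 | ethyl (2E,4S)-6-[(tert-butyldimethylsilyl)oxy]-2,4-dimethylhex-2-enoate | C[C@@H](CCO[Si](C)(C)C(C)(C)C)/C=C(\C)C(=O)OCC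
F2 | step 8 | (2E,4S)-6-[(tert-butyldimethylsilyl)oxy]-2,4-dimethylhex-2-en-1-ol | C[C@@H](CCO[Si](C)(C)C(C)(C)C)/C=C(\C)CO
F3 | step 8 | [(2R,3R)-3-[(2S)-4-[(tert-butyldimethylsilyl)oxy]butan-2-yl]-2-methyloxiran-2-yl]methanol | C[C@@H](CCO[Si](C)(C)C(C)(C)C)[C@H]1O[C@]1(C)CO
F4 | step 8 | (3S)-3-[(2R,3R)-3-(hydroxymethyl)-3-methyloxiran-2-yl]butan-1-ol | C[C@@H](CCO)[C@H]1O[C@]1(C)CO
F5 | step 21 | (4R,5R)-5-[(2R,3R)-1,3-dihydroxybutan-2-yl]-N-methoxy-N,2,2,4-tetramethyl-1,3-dioxolane-4-carboxamide | CON(C)C(=O)[C@]1(C)OC(C)(C)O[C@@H]1[C@H](CO)[C@@H](C)O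
F6 | step 21 | primary tert-butyldimethylsilyl ether of F5 | CON(C)C(=O)[C@]1(C)OC(C)(C)O[C@@H]1[C@H](CO[Si](C)(C)C(C)(C)C)[C@@H](C)O
F7 | step 21 | methyl ketone from oxidation of the secondary hydroxyl of F6 | CON(C)C(=O)[C@]1(C)OC(C)(C)O[C@@H]1[C@H](CO[Si](C)(C)C(C)(C)C)C(C)=O
F8 | step 21 | tert-butyldimethylsilyl ether of 33 | O=C1CC(=O)[C@]2(C)OC(C)(C)O[C@@H]2[C@@H]1CO[Si](C)(C)C(C)(C)C
F9 | step 23 | (3aR,7S,7aR)-5-chloro-7-(hydroxymethyl)-4-methoxy-2,2,3a-trimethyl-7,7a-dihydro-1,3-benzodioxol-6(3aH)-one | O=C1C(Cl)=C(OC)[C@]2(C)OC(C)(C)O[C@@H]2[C@@H]1CO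
F10 | step 23 | tertiary carbinol from addition of the acetylide of 20 to the C4a carbonyl of F9 (new centre undefined) | C[C@H]1CCO[C@@H]1[C@](C)(O)/C=C/C#CC1(O)C(Cl)=C(OC)[C@]2(C)OC(C)(C)O[C@@H]2[C@@H]1CO
F11 | step 25 | 7,8-O-isopropylidene derivative of 37 | C[C@H]1CCO[C@@H]1[C@](C)(O)/C=C/C#CC1=C(Cl)C(=O)[C@]2(C)OC(C)(C)O[C@@H]2[C@@H]1CO
F12 | step 25 | 7,8-O-isopropylidene derivative of 38 | C[C@H]1CCO[C@@H]1[C@](C)(O)/C=C/C1=CC2=C(Cl)C(=O)[C@]3(C)OC(C)(C)O[C@@H]3[C@@H]2CO1
F13 | step 11 | (2R)-2-[(2S,3S)-3-methyloxolan-2-yl]but-3-yn-2-ol | C[C@H]1CCO[C@@H]1[C@](C)(O)C#C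
A1 | alternative 1 | 5-deschloro bicyclic dienone, 7,8-acetonide, side-chain triethylsilyl ether | C[C@H]1CCO[C@@H]1[C@](C)(O[Si](CC)(CC)CC)/C=C/C1=CC2=CC(=O)[C@]3(C)OC(C)(C)O[C@@H]3[C@@H]2CO1
A2 | alternative 1 | methylenepyran carboxylic acid (C6 acid on C7, exocyclic C4a=C5, 7,8-acetonide, triethylsilyl ether) | C[C@H]1CCO[C@@H]1[C@](C)(O[Si](CC)(CC)CC)/C=C/C1=CC(=C)[C@@H](CO1)[C@H]1OC(C)(C)O[C@@]1(C)C(=O)O
A3 | alternative 2 | oxygen-bridged tricyclic pinacolboronate (7-oxanorbornene fused to the pyran) | C[C@H]1CCO[C@@H]1[C@](C)(O)/C=C/[C@H]1C[C@]23C=C(OC)[C@](C)(O2)[C@H](B4OC(C)(C)C(C)(C)O4)[C@@H]3CO1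
A4 | alternative 2 | 3-methoxy-2-methylfuran tethered through C4–C3–O2–C1 to a Z-alkenyl pinacolboronate | C[C@H]1CCO[C@@H]1[C@](C)(O)/C=C/[C@@H](Cc1cc(OC)c(C)o1)OC/C=C\B1OC(C)(C)C(C)(C)O1
A5 | alternative 3 | (7S)-7-hydroxy-7-methyl-3-[(E,3R)-3-hydroxy-3-[(2S,3S)-3-methyloxolan-2-yl]but-1-enyl]-6H-isochromene-6,8(7H)-dione | C[C@H]1CCO[C@@H]1[C@](C)(O)/C=C/C1=CC2=CC(=O)[C@](C)(O)C(=O)C2=CO1
A6 | alternative 3 | 2,4-dihydroxy-6-[(3E,5R)-5-hydroxy-5-[(2S,3S)-3-methyloxolan-2-yl]-2-oxohex-3-en-1-yl]-3-methylbenzaldehyde | C[C@H]1CCO[C@@H]1[C@](C)(O)/C=C/C(=O)Cc1cc(O)c(C)c(O)c1C=O
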